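Watch the tail of Ky, not its peak, and count half-lives there.

| setting | south-west | north-west | flask |
|---|---|---|---|
| Ly | 13 mM | 30 mM | 20 mM |
| Zu | 4.9 mM (held) | 4.9 mM (held) | 4.9 mM (held) |
| remark | run made earlier | run made earlier |  |
| time |  |  | 80 min |

| run | time / min | Ky / % |
|---|---|---|
| south-west | 1.50 | 23.2 |
| south-west | 4.00 | 33.6 |
| south-west | 8.00 | 37.8 |
| south-west | 20.0 | 28.5 |
| south-west | 40.0 | 19.5 |
| south-west | 90.0 | 5.0 |
| north-west | 1.50 | 19.7 |
| north-west | 4.00 | 33.0 |
| north-west | 8.00 | 37.6 |
| north-west | 20.0 | 30.9 |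
| north-west | 40.0 | 21.9 |
| north-west | 90.0 | 7.0 |

(readings scatter by 1 percentage point)

- amounts and yields of Xa count Ux too
- given per volume of solution although it is solid: Ux
- at the start none of Dw is dissolved
- steps thought possible: Ux <-> Xa; Zu <-> Dw; Ly + Dw -> Ej + Xa; Ly + Dw -> Ky + Xa; Dw + Ky -> Yx + Xa; Dw + Ej -> Yx + Xa

- the best time, 80 min at the latest, for Ky
- the amount of Ky, in percent of the Ly charged, at that time

Two views of this flask are in dispute. The supply side holds that Dw arrives from Zu at a fixed rate, so in percent of the charge Ky falls more slowly in the larger charge, by the charge ratio of 2.31 between the north-west and south-west runs. The pseudo-first-order side holds cDw at saturation, so percentages follow the same course whatever the charge.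

From 20.0 min to 90.0 min the south-west run loses 24 percentage points and the north-west run 24 points, a ratio of 0.983, less than the charge ratio. The supply side points to 23.2% against 19.7% at 1.50 min, but that ratio, 1.18, is also smaller.

My own reckoning sums both runs over that interval, which gives a first-order decay constant of 0.0228 min⁻¹ and so the Ky tail half-life 30.3 min. That is 3.79 times the 8.00 min of the highest readings, so I expect this flask near their mean, 37.7%.

The forecast allows for a supply effect, yet holds that Ky against Ly conversion should “follow the same path whatever the Dw supply”, and it gives 38.3% at 7.2 min.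

The flask peaks at 37.2% at 6.69 min, and the forecast stands within tolerance.

    Ux ⇌ Xa, rate k1*(cs1 - [Xa]) while solid is left; crystals form when [Xa] > cs1 (solubility = 0.950 mM, k = 0.720 s⁻¹)
    Zu ⇌ Dw, rate k2*(csat - [Dw]) (kL = 0.740 s⁻¹)
    Ly + Dw → Ej + Xa (k = 1.00 M⁻¹ s⁻¹)
    Ly + Dw → Ky + Xa (k = 0.740 M⁻¹ s⁻¹)
    Dw + Ky → Yx + Xa (k = 0.0700 M⁻¹ s⁻¹)
    Dw + Ej → Yx + Xa (k = 0.620 M⁻¹ s⁻¹)

The supply side has its region in the first seconds, while cDw rises from none: the dissolution half-life of Dw, 0.937 s, is far shorter than the 0.78 min half-life of Dw by the turning of Ly + Dw into Ky + Xa alone, as charged. At the best time cDw stands at 4.87 mM. From 19.5% at 40.0 min, the flask has 1.32 half-lives to run, which gives 7.83%; it holds 8.58%.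

Left until 5.0 h, the same flask has 7.26 more half-lives after 80 min, counted with the half-life read from the two runs, so the count from 8.58% gives an estimate of 0.0563%, which carries the scatter of those readings. The computed amount of Ky there is 0.0927%.

(The earlier runs and the new flask stem from a simulated flask for an exercise; scatter was added.)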